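## Structural features

The target is a halimane-type bicycle: a decalin (ring A = C1–C5 and C10, ring B = C5–C10) whose only ring unsaturation is the trisubstituted C1=C10 alkene, so C5 is the single ring-fusion stereocentre. C4 is quaternary (methyl on the α face, carboxylic acid on the β face) and adjoins C5 (H on the β face). C8 (methyl α) adjoins the second quaternary centre C9 (methyl C20 α, side chain β). The two pairs are separated by C6–C7 and by the sp2 carbon C10. The C9 side chain, C11–C16, is CH2CH2C(CH3)=CHCH2O with an E trisubstituted alkene and a primary allylic propanoate. Fragile points are the allylic ester (ionisation, acyl transfer, no hydrides or hard nucleophiles), the C1=C10 alkene beside quaternary C9 (acid-induced migration), and the neopentyl-type C4 carboxyl, whose esters resist attack at the acyl carbon. The real difficulty is C9: its methyl must enter cis to the C8 methyl, on the more hindered face, and its configuration must be tied to the remote C4/C5 pair. The key step exploits the fact that C20 is allylic to C1=C10. A cyclopropane across C9–C10 of ring B with C20 as its CH2, built under direction of an α hydroxyl at C1 in ring A and opened from a radical at C1, releases the C9 methyl and the C1=C10 alkene together.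

## Logic of the disconnections

30 is cut at the O–acyl bond of the allylic ester to 29, and 29 at the O–CH3 bond of its methyl ester to 28. The allylic propanoate tolerates neither hydride, organometallic nor strongly nucleophilic reagents, so it is made last. The C4 carboxyl is neopentyl-like, so its ester is opened at the alkyl carbon, not the acyl carbon. The forward steps must acylate a primary alcohol beside a free acid and demethylate beside a free allylic alcohol.

28 is cut at C13–C16 and C14–C15 to the terminal alkyne 26. Syn-carbometalation with one-carbon trapping fixes the E geometry by mechanism, which olefination of a methyl ketone would not. The organoaluminium reagent must spare the hindered ester.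

26 is cut at C13≡C14 to aldehyde 25, which comes through alcohol 24 from silyl ether 23. This leaves a three-carbon oxygenated arm on C9 that is inert in all earlier steps.

23 is traced through 22 to 20 by re-forming the C10–C20 bond. The C9 methyl and the C1=C10 alkene are the opened form of a cyclopropylcarbinyl system at C1. This removes the quaternary methyl as a separate problem and turns it into the face selectivity of a cyclopropanation. The forward step must cleave the exocyclic C10–C20 bond and not the ring bond C9–C10.

20 is cut at C9–C20 and C10–C20 to allylic alcohol 18 and 19. The C1 hydroxyl serves first as the directing group and later as the radical leaving group. C9 becomes sp2, so the precursor carries only C4, C5, C8 and the temporary C1 centre. The forward step needs complete α-face delivery to a tetrasubstituted alkene, so the C1 alcohol must be α.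

18 is cut at C1–H to enone 17. The carbinol configuration is assigned to a catalyst-controlled reduction that axial attack on ring A should reinforce.

17 is cut at C9=C10, through the β-alkoxy ketone 16, to 15, in which ring B is open. C10 is the carbon of a silyl enol ether and C9 a ketal carbon. A plain 1,7-diketone aldol would expose C8, α to a free C9 ketone, to enolisation. Closure through an oxocarbenium ion and a regiodefined enol ether avoids this. The Lewis acid must spare the primary silyl ether.

15 is cut at C5–C6 to enone 6 and the Grignard reagent 14, made from chloride 13. The conjugate addition joins the two chiral fragments and delivers the C1–C10 enol ether regiospecifically. It must occur anti to the C4 ester, and both partners must be single enantiomers or the union gives diastereomers.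

13 is the ketal of 12. 12 is cut at C9–C11 to amide 9 and the Grignard reagent 11 (from 10). 9 comes through 8 from lactone 7, whose O–CH2 bond is opened by chloride. C8 is thus taken from the chiral pool, and C6 is carried as a chloride that survives the ketone synthesis.

6 is the ester of acid 5, which comes from aldehyde 4. 4 is cut at C4–C5 and C2–C3 (retro-Diels–Alder) to 1 and 2. An aldehyde dienophile is chosen because a chiral hydrogen-bond donor can activate it enantioselectively. A racemic ring A piece would lose half the material at the union with 14.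

## Other disconnections considered

Alternative 1: Ring A is cut at C4–C5 and C2–C3, leading to the ring B diene A1 (a 1-vinylcyclohexene carrying the C8 and C9 substituents, with allyl as side-chain precursor) and 1. In the forward sense a chiral Lewis acid would bind 1, and the diene C5=C10–C1=C2 would add to give aldehyde A2 with the C1=C10 alkene already in place.
- In its favour: it is convergent, it sets C4 and C5 in one concerted step, and it needs no fragmentation. In ring construction and in step count after the cycloaddition it is better than the chosen plan.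
- Against it: the target needs the formyl group cis to H5, which is the exo orientation of the carbonyl, whereas semicyclic dienes usually react endo. The diene face must be chosen beside a quaternary C9 whose methyl and allyl groups differ little. The two alkyl substituents of the diene direct regiochemistry in opposite senses.
- Comparison: the hardest feature, quaternary C9 cis to the C8 methyl, is not solved but moved into A1. The chosen plan solves it by intramolecular delivery. Overall the gain in steps is offset by weaker stereocontrol.

Alternative 2: Both rings are cut at once, at C8–C9 and C5–C10, to the acyclic trienone A3 (malonate at C4, (E,E)-diene C5=C6–C7=C8, (E)-enone at C9=C10). A Lewis-acid-promoted intramolecular Diels–Alder reaction through the endo transition state would give the cis-fused octalone A4.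
- In its favour: C5, C8, C9 and C10 are set in one stereospecific step from an easily made chain. The cis C8/C9 methyl relationship follows from alkene geometry, which is at least the equal of the directed cyclopropanation for that pair.
- Against it: C9 is a β,β-disubstituted dienophile carbon, so a quaternary centre must form at a deactivated, hindered terminus. Absolute control would rest on a chiral Lewis acid binding a simple ketone. A4 is also far from the target: the C6=C7 alkene must be removed, the C1 ketone turned regioselectively into the C1=C10 alkene, one of two diastereotopic esters reduced to methyl, and a two-carbon arm extended by four carbons.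
- Comparison: ring formation is more economical, but the corrections make the total no shorter. C4 is not controlled by the key step at all, whereas the chosen plan fixes C4 at the outset.

Alternative 3: Ring A is cut at C4–C5 only, to triene A5, in which ring B carries a (2Z,4Z)-dienoate at C10. Thermal disrotatory 6π closure would give the 1(10),2-diene A6.
- In its favour: disrotation translates alkene geometry into the C4/C5 relationship (methyl outside, ester inside). This is stereospecific and therefore better defined than the conjugate addition of the chosen plan. The ester and silyloxypropyl chain are those of 23, so the end game would be the same.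
- Against it: the direction of disrotation is governed only by the remote C8/C9 centres, so diastereomers are likely. A fully substituted terminus with an inward ester raises the barrier and invites 1,7-hydrogen shifts and Z/E isomerisation. The (Z,Z)-dienoate must be made geometrically pure, and C2=C3 must then be saturated selectively within a conjugated diene.
- Comparison: C9 must again be built beforehand, as in alternative 1. Step economy is similar to the chosen plan, but with less control over the link between the two stereochemical pairs.

Key step: step 12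

Remark: atoms carry halimane numbering. α is the face of the C4, C8 and C9 methyl groups of the target, and β the face of H5, the C4 carboxyl and the C9 side chain.

Assumption: the (4R,5R)-diol of step 1 is taken to give (S)-4 by the single-point hydrogen-bond model. The sense is to be confirmed on 6, and the (4S,5S)-diol, equally available, is used if it proves opposite.

## Route

Step 1
Reactants: 1 2-methylprop-2-enal; 2 (1E)-3-{[tert-butyl(dimethyl)silyl]oxy}-N,N-dimethylbuta-1,3-dien-1-amine
Product: 4 (1S)-1-methyl-4-oxocyclohex-2-ene-1-carbaldehyde, via amino silyl enol ether cycloadduct 3 (not isolated)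
Conditions: (4R,5R)-2,2-dimethyl-α,α,α′,α′-tetra(naphthalen-1-yl)-1,3-dioxolane-4,5-dimethanol (20 mol%), toluene, −80 °C; then 1 M HCl, THF, 0 °C
Reagents that add atoms: none
Why: Hydrogen-bond-catalysed Diels–Alder reaction of a 1-amino-3-silyloxy diene with an α-substituted acrolein; the amino terminus bonds to the α-carbon of 1 and the diol shields one face of the bound aldehyde, which sets the quaternary centre (future C4). Acid then hydrolyses the silyl enol ether and eliminates dimethylamine, erasing the second stereocentre of 3.

Step 2
Reactants: 4
Product: 5 (1S)-1-methyl-4-oxocyclohex-2-ene-1-carboxylic acid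
Conditions: NaClO2, NaH2PO4, 2-methylbut-2-ene, t-BuOH–H2O, 0 °C → rt
Reagents that add atoms: sodium chlorite, [Na+].[O-]Cl=O
Why: Pinnick oxidation converts the non-enolisable aldehyde to the acid under buffered conditions that leave the enone and the quaternary centre untouched.

Step 3
Reactants: 5
Product: 6 methyl (1S)-1-methyl-4-oxocyclohex-2-ene-1-carboxylate
Conditions: MeI, K2CO3, DMF, rt
Reagents that add atoms: iodomethane, CI
Why: O-Alkylation of the carboxylate (SN2 on iodomethane) avoids activating the hindered acyl carbon; the weak base does not enolise the ketone.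

Step 4
Reactants: 7 (3R)-3-methyloxolan-2-one
Product: 8 methyl (2R)-4-chloro-2-methylbutanoate
Conditions: SOCl2, MeOH, 0 → 50 °C
Reagents that add atoms: methanol, CO; thionyl chloride, O=S(Cl)Cl
Why: Acid-mediated opening of the lactone by chloride (SN2 at the O–CH2 carbon) with Fischer esterification; thionyl chloride supplies HCl and consumes water, and the α stereocentre is not enolised under these acidic conditions.

Step 5
Reactants: 8
Product: 9 (2R)-4-chloro-N-methoxy-N,2-dimethylbutanamide
Conditions: MeNH(OMe)·HCl, Me3Al, CH2Cl2, 0 °C → reflux
Reagents that add atoms: N,O-dimethylhydroxylamine hydrochloride, CNOC.Cl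
Why: Weinreb aminolysis of the ester by an aluminium amide; the reagent is weakly basic, so neither the α stereocentre nor the primary chloride is affected.

Step 6
Reactants: 9; 10 (3-bromopropoxy)(tert-butyl)dimethylsilane
Product: 12 (3R)-7-{[tert-butyl(dimethyl)silyl]oxy}-1-chloro-3-methylheptan-4-one, via silyloxypropyl Grignard reagent 11 (not isolated)
Conditions: 10, Mg, THF, 40 °C; then 9, THF, 0 °C; aq. NH4Cl
Reagents that add atoms: none
Why: Weinreb ketone synthesis: the Grignard reagent adds once to give a chelated tetrahedral intermediate that collapses to the ketone only on work-up. A primary alkyl chloride is inert to Grignard reagents at 0 °C without a transition-metal catalyst.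

Step 7
Reactants: 12
Product: 13 tert-butyl(3-{2-[(2R)-4-chlorobutan-2-yl]-1,3-dioxolan-2-yl}propoxy)dimethylsilane
Conditions: Me3SiOCH2CH2OSiMe3, Me3SiOTf (5 mol%), CH2Cl2, −78 → −20 °C; pyridine
Reagents that add atoms: 1,2-bis(trimethylsilyloxy)ethane, C[Si](C)(C)OCCO[Si](C)(C)C
Why: Silyl-triflate-catalysed ketalisation at low temperature, driven by formation of hexamethyldisiloxane, masks the ketone for Grignard formation without enolising the adjacent stereocentre (future C8).

Step 8
Reactants: 13; 6
Product: 15 methyl (1S,2S)-2-{(3R)-3-[2-(3-{[tert-butyl(dimethyl)silyl]oxy}propyl)-1,3-dioxolan-2-yl]butyl}-1-methyl-4-[(trimethylsilyl)oxy]cyclohex-3-ene-1-carboxylate, via ketal Grignard reagent 14 (not isolated)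
Conditions: 13, Mg, BrCH2CH2Br (cat.), THF, reflux; then CuBr·SMe2 (10 mol%), Me3SiCl, 6, THF, −78 → −40 °C; Et3N, cold aq. NaHCO3
Reagents that add atoms: chlorotrimethylsilane, C[Si](C)(C)Cl
Why: Copper-catalysed, chlorosilane-accelerated conjugate addition of a Grignard reagent to a 4,4-disubstituted cyclohexenone. Axial attack is expected anti to the pseudoaxial ester (the slimmer group and the better σ-acceptor), which places C6 cis to the C4 methyl and H5 on the β face. The enolate is trapped regiospecifically as the C1–C10 silyl enol ether.

Step 9
Reactants: 15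
Product: 16 methyl (1S,6R,8aS)-5-(3-{[tert-butyl(dimethyl)silyl]oxy}propyl)-5-(2-hydroxyethoxy)-1,6-dimethyl-4-oxodecahydronaphthalene-1-carboxylate (mixture at C9 and C10)
Conditions: TiCl4, CH2Cl2, −78 °C; aq. NaHCO3
Reagents that add atoms: none
Why: Intramolecular Mukaiyama aldol-type addition of the silyl enol ether to the oxocarbenium ion released from the dioxolane (6-exo closure of ring B, C9–C10 bond). No free C9 ketone is ever present, so C8 cannot epimerise by enolisation, and the new centres at C9 and C10 are removed in the next step.

Step 10
Reactants: 16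
Product: 17 methyl (1S,6R,8aS)-5-(3-{[tert-butyl(dimethyl)silyl]oxy}propyl)-1,6-dimethyl-4-oxo-1,2,3,4,6,7,8,8a-octahydronaphthalene-1-carboxylate
Conditions: DBU, toluene, 60 °C
Reagents that add atoms: none
Why: E1cB elimination of the β-alkoxy group through the C10 enolate can only give the conjugated C9=C10 enone; with a tertiary ether in place of a free aldol there is no retro-aldol pathway.

Step 11
Reactants: 17
Product: 18 methyl (1S,4S,6R,8aS)-5-(3-{[tert-butyl(dimethyl)silyl]oxy}propyl)-4-hydroxy-1,6-dimethyl-1,2,3,4,6,7,8,8a-octahydronaphthalene-1-carboxylate (C1 hydroxyl α)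
Conditions: (R)-1-methyl-3,3-diphenyltetrahydro-1H,3H-pyrrolo[1,2-c][1,3,2]oxazaborole (30 mol%), BH3·SMe2, THF, −30 → 0 °C; MeOH
Reagents that add atoms: none
Why: Corey–Bakshi–Shibata reduction with the alkene-bearing C10 side as the large group; the (R)-oxazaborolidine should deliver hydride to the β face of C1 and give the (S)-configured α alcohol. This is also the product of axial attack on ring A, so catalyst and substrate should be matched.

Step 12
Reactants: 18; 19 diiodomethane
Product: 20 methyl ester of the 9α,10α-methano alcohol (C20 methylene bridging C9 and C10 on the α face; C1 hydroxyl α; C9 silyloxypropyl chain β; C4, C5, C8 as in 18)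
Conditions: Et2Zn, CH2I2, CH2Cl2, −10 °C → rt; aq. NH4Cl
Reagents that add atoms: diiodomethane (19), ICI
Why: Hydroxyl-directed Simmons–Smith cyclopropanation in the Furukawa variant; the closest known type is the syn-cyclopropanation of cyclic allylic alcohols. Et2Zn deprotonates the C1 hydroxyl and forms with 19 an iodomethylzinc carbenoid, which is held by the zinc alkoxide and transfers CH2 to C9=C10 through a concerted butterfly-type transition state. The three-membered ring (C9, C10, C20) closes in one [2+1] event, with C9–C20 and C10–C20 forming on the same face. A(1,3) strain between the C1 substituent and C11 turns the C1–O bond roughly perpendicular to the alkene plane, so the α oxygen sits directly under the α face. Both new stereocentres are therefore controlled by the C1 carbinol: C20 enters α at C9 and C10, and the C11 chain is left β at C9. The step needs face selectivity against the steric bias of the α C8 methyl, which intramolecular delivery should secure. It also needs chemoselectivity, which is assured because the electron-rich tetrasubstituted alkene is the only alkene in 18 and the ester and silyl ether do not react with the carbenoid.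

Step 13
Reactants: 20
Product: 22 O-alkyl S-methyl dithiocarbonate (xanthate) of 20 at the C1 oxygen, via sodium xanthate 21 (not isolated)
Conditions: NaH, imidazole (cat.), THF, 0 °C; CS2, rt; MeI
Reagents that add atoms: carbon disulfide, S=C=S; iodomethane, CI
Why: Xanthate formation from the sodium alkoxide, carbon disulfide and iodomethane gives the radical precursor for Barton–McCombie C–O homolysis; the ester is not enolisable and the silyl ether is stable to NaH.

Step 14
Reactants: 22
Product: 23 methyl (1S,5S,6R,8aS)-5-(3-{[tert-butyl(dimethyl)silyl]oxy}propyl)-1,5,6-trimethyl-1,2,3,5,6,7,8,8a-octahydronaphthalene-1-carboxylate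
Conditions: Bu3SnH (0.5 M), 2,2′-azobis(2-methylpropionitrile) (cat.), toluene, 100 °C
Reagents that add atoms: none
Why: Barton–McCombie fragmentation gives the C1 cyclopropylcarbinyl radical, whose singly occupied orbital is aligned with the axial C10–C20 bond, so β-scission gives the C1=C10 alkene and a primary C20 radical on C9. Concentrated stannane reduces this radical to the C9 methyl before it can re-close and leak to the ring-enlarged tertiary radical. C9 keeps the configuration fixed in step 12.

Step 15
Reactants: 23
Product: 24 methyl (1S,5S,6R,8aS)-5-(3-hydroxypropyl)-1,5,6-trimethyl-1,2,3,5,6,7,8,8a-octahydronaphthalene-1-carboxylate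
Conditions: Bu4NF, THF, 0 °C → rt
Reagents that add atoms: none
Why: Fluoride cleavage of the primary silyl ether; the hindered ester and the alkene are inert.

Step 16
Reactants: 24
Product: 25 methyl (1S,5S,6R,8aS)-1,5,6-trimethyl-5-(3-oxopropyl)-1,2,3,5,6,7,8,8a-octahydronaphthalene-1-carboxylate
Conditions: Dess–Martin periodinane, NaHCO3, CH2Cl2, 0 °C → rt
Reagents that add atoms: none
Why: Dess–Martin oxidation gives the aldehyde under buffered, non-acidic conditions that leave the trisubstituted alkene in place.

Step 17
Reactants: 25
Product: 26 methyl (1S,5S,6R,8aS)-5-(but-3-yn-1-yl)-1,5,6-trimethyl-1,2,3,5,6,7,8,8a-octahydronaphthalene-1-carboxylate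
Conditions: dimethyl (1-diazo-2-oxopropyl)phosphonate, K2CO3, MeOH, 0 °C → rt
Reagents that add atoms: dimethyl (1-diazo-2-oxopropyl)phosphonate, COP(=O)(OC)C(=[N+]=[N-])C(C)=O
Why: Seyferth–Gilbert homologation in the Ohira–Bestmann variant: the diazomethylphosphonate anion formed by methanolysis adds to the aldehyde, and the derived alkylidene carbene rearranges to the terminal alkyne (adds C14). The carbonate base leaves the hindered ester intact.

Step 18
Reactants: 26
Product: 28 methyl (1S,5S,6R,8aS)-5-[(3E)-5-hydroxy-3-methylpent-3-en-1-yl]-1,5,6-trimethyl-1,2,3,5,6,7,8,8a-octahydronaphthalene-1-carboxylate, via alkenyldimethylalane 27 (not isolated)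
Conditions: Me3Al, (C5H5)2ZrCl2 (25 mol%), CH2Cl2, 0 °C → rt; then (CH2O)n, THF, 0 °C → rt; aq. potassium sodium tartrate
Reagents that add atoms: trimethylaluminium, C[Al](C)C; formaldehyde (as paraformaldehyde), C=O
Why: Zirconium-catalysed Negishi carboalumination adds methyl and aluminium syn across the terminal alkyne with methyl on the internal carbon (C13); the alkenylalane is then hydroxymethylated by formaldehyde with retention, which fixes the E geometry. The neopentyl-type methyl ester is too hindered to be attacked by the alane at or below room temperature.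

Step 19
Reactants: 28
Product: 29 (1S,5S,6R,8aS)-5-[(3E)-5-hydroxy-3-methylpent-3-en-1-yl]-1,5,6-trimethyl-1,2,3,5,6,7,8,8a-octahydronaphthalene-1-carboxylic acid
Conditions: NaSEt, DMF, 100 °C; then 1 M HCl
Reagents that add atoms: none
Why: SN2 demethylation by thiolate at the ester methyl group cleaves the O–CH3 bond and bypasses the hindered acyl carbon; the allylic alcohol and both alkenes are inert to thiolate.

Step 20
Reactants: 29
Product: 30 (1S,5S,6R,8aS)-1,5,6-trimethyl-5-[(3E)-3-methyl-5-(propanoyloxy)pent-3-en-1-yl]-1,2,3,5,6,7,8,8a-octahydronaphthalene-1-carboxylic acid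
Conditions: (EtCO)2O, pyridine, 4-(dimethylamino)pyridine (cat.), CH2Cl2, 0 °C → rt; then aq. NaHCO3–THF; acidify to pH 3
Reagents that add atoms: propanoic anhydride, CCC(=O)OC(=O)CC
Why: Nucleophilic catalysis acylates the primary allylic alcohol. The hindered acid can at most form a mixed anhydride, which the aqueous bicarbonate work-up hydrolyses at its unhindered propanoyl carbon.

## Compound list

1 | 2-methylprop-2-enal (methacrolein) | C=C(C)C=O | starting material
2 | (1E)-3-{[tert-butyl(dimethyl)silyl]oxy}-N,N-dimethylbuta-1,3-dien-1-amine | CN(C)/C=C/C(=C)O[Si](C)(C)C(C)(C)C | starting material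
3 | (1S,2R)-4-{[tert-butyl(dimethyl)silyl]oxy}-2-(dimethylamino)-1-methylcyclohex-3-ene-1-carbaldehyde (endo adduct, not isolated) | C1CC(O[Si](C)(C)C(C)(C)C)=C[C@@H](N(C)C)[C@@]1(C)C=O | intermediate
4 | (1S)-1-methyl-4-oxocyclohex-2-ene-1-carbaldehyde | O=C1CC[C@](C)(C=O)C=C1 | intermediate
5 | (1S)-1-methyl-4-oxocyclohex-2-ene-1-carboxylic acid | O=C1CC[C@](C)(C(=O)O)C=C1 | intermediate
6 | methyl (1S)-1-methyl-4-oxocyclohex-2-ene-1-carboxylate | O=C1CC[C@](C)(C(=O)OC)C=C1 | intermediate
7 | (3R)-3-methyloxolan-2-one ((R)-α-methyl-γ-butyrolactone) | C[C@@H]1CCOC1=O | starting material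
8 | methyl (2R)-4-chloro-2-methylbutanoate | C[C@@H](C(=O)OC)CCCl | intermediate
9 | (2R)-4-chloro-N-methoxy-N,2-dimethylbutanamide | C[C@@H](C(=O)N(C)OC)CCCl | intermediate
10 | (3-bromopropoxy)(tert-butyl)dimethylsilane | BrCCCO[Si](C)(C)C(C)(C)C | starting material
11 | (3-{[tert-butyl(dimethyl)silyl]oxy}propyl)magnesium bromide (not isolated) | CC(C)(C)[Si](C)(C)OCCC[Mg]Br | intermediate
12 | (3R)-7-{[tert-butyl(dimethyl)silyl]oxy}-1-chloro-3-methylheptan-4-one | C[C@@H](C(=O)CCCO[Si](C)(C)C(C)(C)C)CCCl | intermediate
13 | tert-butyl(3-{2-[(2R)-4-chlorobutan-2-yl]-1,3-dioxolan-2-yl}propoxy)dimethylsilane | C[C@@H](C1(CCCO[Si](C)(C)C(C)(C)C)OCCO1)CCCl | intermediate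
14 | {(3R)-3-[2-(3-{[tert-butyl(dimethyl)silyl]oxy}propyl)-1,3-dioxolan-2-yl]butyl}magnesium chloride (not isolated) | C[C@@H](C1(CCCO[Si](C)(C)C(C)(C)C)OCCO1)CC[Mg]Cl | intermediate
15 | methyl (1S,2S)-2-{(3R)-3-[2-(3-{[tert-butyl(dimethyl)silyl]oxy}propyl)-1,3-dioxolan-2-yl]butyl}-1-methyl-4-[(trimethylsilyl)oxy]cyclohex-3-ene-1-carboxylate | C[Si](C)(C)OC1=C[C@H](CC[C@@H](C)C2(CCCO[Si](C)(C)C(C)(C)C)OCCO2)[C@@](C)(C(=O)OC)CC1 | intermediate
16 | methyl (1S,6R,8aS)-5-(3-{[tert-butyl(dimethyl)silyl]oxy}propyl)-5-(2-hydroxyethoxy)-1,6-dimethyl-4-oxodecahydronaphthalene-1-carboxylate (epimer mixture at C9 and C10) | O=C1CC[C@](C)(C(=O)OC)[C@H]2CC[C@@H](C)C(CCCO[Si](C)(C)C(C)(C)C)(OCCO)C12 | intermediate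
17 | methyl (1S,6R,8aS)-5-(3-{[tert-butyl(dimethyl)silyl]oxy}propyl)-1,6-dimethyl-4-oxo-1,2,3,4,6,7,8,8a-octahydronaphthalene-1-carboxylate | O=C1CC[C@](C)(C(=O)OC)[C@H]2CC[C@@H](C)C(CCCO[Si](C)(C)C(C)(C)C)=C12 | intermediate
18 | methyl (1S,4S,6R,8aS)-5-(3-{[tert-butyl(dimethyl)silyl]oxy}propyl)-4-hydroxy-1,6-dimethyl-1,2,3,4,6,7,8,8a-octahydronaphthalene-1-carboxylate (C1 hydroxyl α; precursor of the key step) | CC(C)(C)[Si](C)(C)OCCCC1=C2[C@@H](O)CC[C@](C)(C(=O)OC)[C@H]2CC[C@H]1C | intermediate
19 | diiodomethane | ICI | starting material
20 | methyl ester of the 9α,10α-methano C1 α-alcohol (C20 methylene on the α face across C9–C10; C9 silyloxypropyl chain β; C4 methyl α and ester β; H5 β; C8 methyl α) | CC(C)(C)[Si](C)(C)OCCC[C@]12C[C@]13[C@@H](O)CC[C@](C)(C(=O)OC)[C@H]3CC[C@H]2C | intermediate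
21 | sodium O-alkyl dithiocarbonate of 20 at the C1 oxygen (not isolated) | CC(C)(C)[Si](C)(C)OCCC[C@]12C[C@]13[C@@H](OC(=S)[S-])CC[C@](C)(C(=O)OC)[C@H]3CC[C@H]2C.[Na+] | intermediate
22 | O-alkyl S-methyl dithiocarbonate of 20 at the C1 oxygen | CC(C)(C)[Si](C)(C)OCCC[C@]12C[C@]13[C@@H](OC(=S)SC)CC[C@](C)(C(=O)OC)[C@H]3CC[C@H]2C | intermediate
23 | methyl (1S,5S,6R,8aS)-5-(3-{[tert-butyl(dimethyl)silyl]oxy}propyl)-1,5,6-trimethyl-1,2,3,5,6,7,8,8a-octahydronaphthalene-1-carboxylate | CC(C)(C)[Si](C)(C)OCCC[C@]1(C)C2=CCC[C@](C)(C(=O)OC)[C@H]2CC[C@H]1C | intermediate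
24 | methyl (1S,5S,6R,8aS)-5-(3-hydroxypropyl)-1,5,6-trimethyl-1,2,3,5,6,7,8,8a-octahydronaphthalene-1-carboxylate | OCCC[C@]1(C)C2=CCC[C@](C)(C(=O)OC)[C@H]2CC[C@H]1C | intermediate
25 | methyl (1S,5S,6R,8aS)-1,5,6-trimethyl-5-(3-oxopropyl)-1,2,3,5,6,7,8,8a-octahydronaphthalene-1-carboxylate | O=CCC[C@]1(C)C2=CCC[C@](C)(C(=O)OC)[C@H]2CC[C@H]1C | intermediate
26 | methyl (1S,5S,6R,8aS)-5-(but-3-yn-1-yl)-1,5,6-trimethyl-1,2,3,5,6,7,8,8a-octahydronaphthalene-1-carboxylate | C#CCC[C@]1(C)C2=CCC[C@](C)(C(=O)OC)[C@H]2CC[C@H]1C | intermediate
27 | (E)-alkenyldimethylalane from 26 (aluminium on C14, cis to the new C13 methyl; not isolated) | C[Al](C)/C=C(\C)CC[C@]1(C)C2=CCC[C@](C)(C(=O)OC)[C@H]2CC[C@H]1C | intermediate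
28 | methyl (1S,5S,6R,8aS)-5-[(3E)-5-hydroxy-3-methylpent-3-en-1-yl]-1,5,6-trimethyl-1,2,3,5,6,7,8,8a-octahydronaphthalene-1-carboxylate | OC/C=C(\C)CC[C@]1(C)C2=CCC[C@](C)(C(=O)OC)[C@H]2CC[C@H]1C | intermediate
29 | (1S,5S,6R,8aS)-5-[(3E)-5-hydroxy-3-methylpent-3-en-1-yl]-1,5,6-trimethyl-1,2,3,5,6,7,8,8a-octahydronaphthalene-1-carboxylic acid | OC/C=C(\C)CC[C@]1(C)C2=CCC[C@](C)(C(=O)O)[C@H]2CC[C@H]1C | intermediate
30 | (1S,5S,6R,8aS)-1,5,6-trimethyl-5-[(3E)-3-methyl-5-(propanoyloxy)pent-3-en-1-yl]-1,2,3,5,6,7,8,8a-octahydronaphthalene-1-carboxylic acid | CCC(=O)OC/C=C(\C)CC[C@]1(C)C2=CCC[C@](C)(C(=O)O)[C@H]2CC[C@H]1C | target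

## Step count and least certain steps

Total: 20 steps. Longest linear sequence: 17 steps (7 to 30, steps 4–20). The ring A branch (steps 1–3) joins at step 8.

Step 12 (key step). Methylene transfer may be slow or incomplete, because the alkene is tetrasubstituted and its α face is also flanked by the C8 methyl. Lewis-acidic ZnI2 may in addition ionise the allylic or cyclopropylcarbinyl alcohol or loosen the silyl ether. Fallback, from 18 to 23, with carbon delivered by a sigmatropic shift instead of a carbenoid: 18 is vinylated with ethyl vinyl ether and Hg(OCOCF3)2 (cat.) to the O-vinyl ether F1. Heating in decane at about 170 °C effects a Claisen rearrangement that moves the two-carbon unit suprafacially from the α oxygen at C1 to the α face of C9 and forms C1=C10, giving the C9 acetaldehyde F2. Tsuji–Wilkinson decarbonylation with RhCl(PPh3)3 (1 equiv, toluene, reflux) turns CH2CHO into the C9 methyl and returns to 23.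

Step 8. Facial discrimination may be insufficient, because methyl and ester at C4 differ little in size and the preference rests on a conformational and electronic bias. Some 1,2-addition is also possible. Fallback, from 15 to 16, with C5 set by hydride instead of carbon delivery: 15 as a C5-epimer mixture is oxidised by the Saegusa–Ito method (Pd(OAc)2, MeCN, rt) to the 3-substituted enone F3, which no longer has a C5 centre. Copper-hydride conjugate reduction under ligand control (CuCl, NaOt-Bu, the antipode of a bulky chiral bisphosphine that places hydride on the β face of C5, PhMe2SiH, toluene) gives the dimethyl(phenyl)silyl enol ether F4 as one C5 epimer. F4 is cyclised with TiCl4 as in step 9 and rejoins the route at 16.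

Step 9. Protodesilylation of the enol ether may precede C–C bond formation. The oxocarbenium ion may lose a proton to an enol ether, which would scramble C8, and the primary silyl ether may be cleaved by the Lewis acid. Fallback, from 15 to 17, under thermodynamic instead of kinetic control: pyridinium p-toluenesulfonate in wet acetone removes the enol silane and the ketal to give the diketone F5. KOH in MeOH at rt then effects aldol condensation to 17. Any epimerisation at C8 should be corrected in the enone, where A(1,2) strain with C11 favours the pseudoaxial α methyl required.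

Step 14. The C1 radical may open the ring bond C9–C10 (ring-enlarged tertiary radical), or the C20 radical may re-close and leak to that product if hydrogen transfer is slow. Premature reduction of the xanthate adduct radical is a lesser risk. Fallback, from 20 to 23, with ionic instead of radical opening: 20 is mesylated (MsCl, Et3N, CH2Cl2, −30 °C) and treated with LiBr in THF. The cyclopropylcarbinyl cation is opened by bromide at the unhindered CH2 (Julia-type homoallyl rearrangement) to the homoallylic bromide F6, which already has the C1=C10 alkene. Reduction with concentrated Bu3SnH and a radical initiator at 80 °C gives 23; here the C20 radical is formed directly and is reduced faster than it can re-close.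

Step 18. Hydroxymethylation of the alkenylalane may be sluggish, ending in protonolysis to the 2-methylalkene, and methyl transfer to the ester may begin on long exposure. Fallback, from 26 to 28, with C15 introduced by a chromium-mediated addition: the carboalumination mixture is quenched with I2 to give the (E)-vinyl iodide F7. Nozaki–Hiyama–Kishi coupling with paraformaldehyde (CrCl2, NiCl2 cat., DMF–THF) forms the allylic alcohol with retention and without touching the ester, returning to 28.

## Further compounds

F1 | step 12 | O-vinyl ether of 18 at the C1 α oxygen | CC(C)(C)[Si](C)(C)OCCCC1=C2[C@@H](OC=C)CC[C@](C)(C(=O)OC)[C@H]2CC[C@H]1C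
F2 | step 12 | analogue of 23 with an α 2-oxoethyl group on C9 in place of the C9 methyl | CC(C)(C)[Si](C)(C)OCCC[C@]1(CC=O)C2=CCC[C@](C)(C(=O)OC)[C@H]2CC[C@H]1C
F3 | step 8 | methyl (1S)-2-{(3R)-3-[2-(3-{[tert-butyl(dimethyl)silyl]oxy}propyl)-1,3-dioxolan-2-yl]butyl}-1-methyl-4-oxocyclohex-2-ene-1-carboxylate | O=C1CC[C@](C)(C(=O)OC)C(CC[C@@H](C)C2(CCCO[Si](C)(C)C(C)(C)C)OCCO2)=C1
F4 | step 8 | dimethyl(phenyl)silyl enol ether analogue of 15, (1S,2S) | C[Si](C)(c1ccccc1)OC1=C[C@H](CC[C@@H](C)C2(CCCO[Si](C)(C)C(C)(C)C)OCCO2)[C@@](C)(C(=O)OC)CC1
F5 | step 9 | methyl (1S,2S)-2-[(3R)-7-{[tert-butyl(dimethyl)silyl]oxy}-3-methyl-4-oxoheptyl]-1-methyl-4-oxocyclohexane-1-carboxylate | O=C1C[C@H](CC[C@@H](C)C(=O)CCCO[Si](C)(C)C(C)(C)C)[C@@](C)(C(=O)OC)CC1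
F6 | step 14 | analogue of 23 with an α bromomethyl group on C9 in place of the C9 methyl | CC(C)(C)[Si](C)(C)OCCC[C@]1(CBr)C2=CCC[C@](C)(C(=O)OC)[C@H]2CC[C@H]1C
F7 | step 18 | methyl (1S,5S,6R,8aS)-5-[(3E)-4-iodo-3-methylbut-3-en-1-yl]-1,5,6-trimethyl-1,2,3,5,6,7,8,8a-octahydronaphthalene-1-carboxylate | I/C=C(\C)CC[C@]1(C)C2=CCC[C@](C)(C(=O)OC)[C@H]2CC[C@H]1C
A1 | alternative 1 | (5R,6S)-1-ethenyl-5,6-dimethyl-6-(prop-2-en-1-yl)cyclohex-1-ene | C=CC[C@]1(C)C(C=C)=CCC[C@H]1C
A2 | alternative 1 | (1S,5S,6R,8aS)-1,5,6-trimethyl-5-(prop-2-en-1-yl)-1,2,3,5,6,7,8,8a-octahydronaphthalene-1-carbaldehyde | C=CC[C@]1(C)C2=CCC[C@](C)(C=O)[C@H]2CC[C@H]1C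
A3 | alternative 2 | dimethyl 2-[(4E)-7-{[tert-butyl(dimethyl)silyl]oxy}-5-methyl-3-oxohept-4-en-1-yl]-2-[(1E,3E)-penta-1,3-dien-1-yl]propanedioate | C/C=C/C=C/C(C(=O)OC)(C(=O)OC)CCC(=O)/C=C(\C)CCO[Si](C)(C)C(C)(C)C
A4 | alternative 2 | cis-fused C1-oxo-6-octalin 4,4-dimethyl diester with C8 α methyl, C9 α methyl and C9 β 2-silyloxyethyl (H5 and H10 β) | CC(C)(C)[Si](C)(C)OCC[C@]1(C)[C@H]2C(=O)CCC(C(=O)OC)(C(=O)OC)[C@H]2C=C[C@H]1C
A5 | alternative 3 | methyl (2Z,4Z)-5-[(5R,6S)-6-(3-{[tert-butyl(dimethyl)silyl]oxy}propyl)-5,6-dimethylcyclohex-1-en-1-yl]-2-methylpenta-2,4-dienoate | CC(C)(C)[Si](C)(C)OCCC[C@]1(C)C(/C=C\C=C(\C)C(=O)OC)=CCC[C@H]1C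
A6 | alternative 3 | 1(10),2-hexalin methyl ester with C9 β silyloxypropyl chain (C4, C5, C8, C9 as in 23) | CC(C)(C)[Si](C)(C)OCCC[C@]1(C)C2=CC=C[C@](C)(C(=O)OC)[C@H]2CC[C@H]1C
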